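## Retrosynthetic overview

1. Ring C (the pyranone) is closed last at the O1–C2 bond: enantioselective intramolecular oxa-Michael addition of the 2'-hydroxyl of an α-aryl enone, with catalyst-controlled protonation setting C3 as R.
2. The enone comes from α-methylenation (one carbon from formaldehyde) of a 2,4-dihydroxy-3-prenyl deoxybenzoin.
3. The prenyl group is placed on the carbon between the two phenolic oxygens of the unprenylated deoxybenzoin.
4. The deoxybenzoin comes from Friedel–Crafts acylation of resorcinol (ring A) with (2,2-dimethylchroman-6-yl)acetic acid (ring B).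
5. Ring order: the dimethylpyran ring on ring B first (4-hydroxyphenylacetic acid plus isoprene), ring C last.

Assumption: the sense of induction of the new cyclization in step 5 cannot be predicted with certainty; the enantiomer of the acid that leads to the 3R product is assigned by a calibration run.

## Route

Step 1
Reactants: 1 4-hydroxyphenylacetic acid; 2 isoprene
Product: 4 2-(2,2-dimethylchroman-6-yl)acetic acid, via ortho-prenylphenol acid 3 (not isolated)
Conditions: 2 (1.5 equiv), 85% H3PO4, toluene, 35 °C, 24 h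
Reagents that add atoms: none
Why: Acid-catalysed Friedel–Crafts prenylation ortho to the phenol (para position blocked) gives 3, whose alkene is protonated to the tertiary cation and trapped by the phenol oxygen (Markovnikov hydroalkoxylation) to close the 2,2-dimethylchroman ring; no stereocenter is formed.

Step 2
Reactants: 4 2-(2,2-dimethylchroman-6-yl)acetic acid; 5 resorcinol
Product: 6 1-(2,4-dihydroxyphenyl)-2-(2,2-dimethylchroman-6-yl)ethan-1-one
Conditions: BF3·OEt2 (neat, 5 equiv), 85 °C, 2 h; then H2O
Reagents that add atoms: none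
Why: BF3-mediated Friedel–Crafts (Nencki-type) acylation takes place at C4 of resorcinol, the position ortho and para to the two hydroxyls, and the chroman ether survives because it is the thermodynamic product under acid; no stereocenter is formed.

Step 3
Reactants: 6 1-(2,4-dihydroxyphenyl)-2-(2,2-dimethylchroman-6-yl)ethan-1-one; 7 prenyl bromide
Product: 8 1-[2,4-dihydroxy-3-(3-methylbut-2-en-1-yl)phenyl]-2-(2,2-dimethylchroman-6-yl)ethan-1-one
Conditions: 7 (1.1 equiv), KOH (2.2 equiv), H2O, 0 °C to rt, 16 h, N2; then 1 M HCl; chromatography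
Reagents that add atoms: none
Why: Phenolate C-alkylation in water, where hydrogen bonding shields the oxygens, goes mainly to the doubly activated carbon between the two oxygens; about 25–35% of 8 is expected after separation from the C5 and O-prenyl isomers, with 6 recovered and recycled.

Step 4
Reactants: 8 1-[2,4-dihydroxy-3-(3-methylbut-2-en-1-yl)phenyl]-2-(2,2-dimethylchroman-6-yl)ethan-1-one
Product: 10 1-[2,4-dihydroxy-3-(3-methylbut-2-en-1-yl)phenyl]-2-(2,2-dimethylchroman-6-yl)prop-2-en-1-one, via Mannich base 9 (not isolated)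
Conditions: (CH2O)n (3 equiv), i-Pr2NH·CF3CO2H (1 equiv), CF3CO2H (10 mol%), THF, 65 °C, 3 h; rapid chromatography, used at once
Reagents that add atoms: paraformaldehyde (as formaldehyde), C=O
Why: Mannich condensation of the readily formed enol of the benzyl ketone with the iminium ion gives 9, which loses diisopropylamine by β-elimination (α-methylenation); the acidic medium keeps the chelated 2'-hydroxyl un-ionised so ring closure does not run ahead, and any racemic isoflavanone formed is removed on the column.

Step 5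
Reactants: 10 1-[2,4-dihydroxy-3-(3-methylbut-2-en-1-yl)phenyl]-2-(2,2-dimethylchroman-6-yl)prop-2-en-1-one
Product: 12 (3R)-7-hydroxy-3-(2,2-dimethylchroman-6-yl)-8-(3-methylbut-2-en-1-yl)chroman-4-one, via chromenol enol 11 (not isolated)
Conditions: 3,3'-bis(2,4,6-triisopropylphenyl)-1,1'-binaphthyl-2,2'-diyl hydrogen phosphate (C50H57O4P, 5 mol%, the enantiomer that gives 3R), toluene (0.02 M), 4 Å molecular sieves, −20 °C, 24–48 h; filtration through silica
Reagents that add atoms: none
Why: Proposed new method: the phosphoric acid binds the chelated 2'-hydroxyl through its P=O oxygen and the enone carbonyl through its P–OH, which triggers 6-endo-trig oxa-Michael attack of the phenol oxygen on the terminal CH2 (O1–C2 bond, ring C) to give the achiral enol 11, which stays hydrogen-bonded in the chiral pocket and is protonated on one face of C3 by the same acid acting as a proton shuttle, so C3 is set as R under catalyst control; the closest known reactions are the racemic base-mediated oxa-Michael closure of 2'-hydroxy-α-methylene deoxybenzoins to isoflavanones and chiral phosphoric acid-catalysed enantioselective protonation of enols and silyl enol ethers of 2-aryl cyclic ketones and of aza- and sulfa-Michael adducts of α-substituted vinyl ketones, whose merger in a C–O ring closure to an isoflavanone is untested.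

## Compound list

1 | 4-hydroxyphenylacetic acid | OC(=O)Cc1ccc(O)cc1 | starting material
2 | isoprene (2-methylbuta-1,3-diene) | C=CC(C)=C | starting material
3 | 2-[4-hydroxy-3-(3-methylbut-2-en-1-yl)phenyl]acetic acid | OC(=O)Cc1ccc(O)c(CC=C(C)C)c1 | intermediate
4 | 2-(2,2-dimethylchroman-6-yl)acetic acid | OC(=O)Cc1ccc2OC(C)(C)CCc2c1 | intermediate
5 | resorcinol (benzene-1,3-diol) | Oc1cccc(O)c1 | starting material
6 | 1-(2,4-dihydroxyphenyl)-2-(2,2-dimethylchroman-6-yl)ethan-1-one | O=C(Cc1ccc2OC(C)(C)CCc2c1)c1ccc(O)cc1O | intermediate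
7 | prenyl bromide (1-bromo-3-methylbut-2-ene) | CC(C)=CCBr | starting material
8 | 1-[2,4-dihydroxy-3-(3-methylbut-2-en-1-yl)phenyl]-2-(2,2-dimethylchroman-6-yl)ethan-1-one | CC(C)=CCc1c(O)ccc(C(=O)Cc2ccc3OC(C)(C)CCc3c2)c1O | intermediate
9 | 3-(diisopropylamino)-1-[2,4-dihydroxy-3-(3-methylbut-2-en-1-yl)phenyl]-2-(2,2-dimethylchroman-6-yl)propan-1-one (racemic Mannich base) | CC(C)=CCc1c(O)ccc(C(=O)C(CN(C(C)C)C(C)C)c2ccc3OC(C)(C)CCc3c2)c1O | intermediate
10 | 1-[2,4-dihydroxy-3-(3-methylbut-2-en-1-yl)phenyl]-2-(2,2-dimethylchroman-6-yl)prop-2-en-1-one | CC(C)=CCc1c(O)ccc(C(=O)C(=C)c2ccc3OC(C)(C)CCc3c2)c1O | intermediate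
11 | 3-(2,2-dimethylchroman-6-yl)-8-(3-methylbut-2-en-1-yl)-2H-chromene-4,7-diol (enol) | CC(C)=CCc1c(O)ccc2c1OCC(c1ccc3OC(C)(C)CCc3c1)=C2O | intermediate
12 | (3R)-7-hydroxy-3-(2,2-dimethylchroman-6-yl)-8-(3-methylbut-2-en-1-yl)chroman-4-one | CC(C)=CCc1c(O)ccc2c1OC[C@@H](c1ccc3c(c1)CCC(C)(C)O3)C2=O | target

## Step count and risks

Total steps: 5. Longest linear sequence: 5 steps (1 → 4 → 6 → 8 → 10 → 12).

The three steps most likely to fail:

**Step 3** (regioselectivity of the C-prenylation; O-alkylation, C5-alkylation and double alkylation compete). The fallback sets out from 6 and returns at 8. The 4-hydroxyl of 6 (the chelated 2-hydroxyl stays free) is alkylated with 3-chloro-3-methylbut-1-yne (K2CO3, KI, acetone, reflux) to the propargyl ether 1-[2-hydroxy-4-(2-methylbut-3-yn-2-yloxy)phenyl]-2-(2,2-dimethylchroman-6-yl)ethan-1-one F1. Semihydrogenation (H2, Pd on CaCO3 poisoned with Pb(OAc)2, quinoline, EtOAc) gives the 1,1-dimethylallyl ether 1-[2-hydroxy-4-(2-methylbut-3-en-2-yloxy)phenyl]-2-(2,2-dimethylchroman-6-yl)ethan-1-one F2. Aromatic Claisen rearrangement (N,N-diethylaniline, 130 °C) then delivers the allyl unit with transposition, that is as a prenyl group, to the carbon between the two oxygens, the position favoured by bond fixation in the chelated 2-hydroxyaryl ketone, and gives 8.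

**Step 4** (free phenols: premature racemic ring closure, aminomethylation of ring A at C5, oligomerisation of 10). The fallback sets out from 8 and returns at 10. Both phenols are silylated (t-BuMe2SiCl, imidazole, 4-(dimethylamino)pyridine, DMF, 50 °C) to the bis-silyl ether 1-[2,4-bis(tert-butyldimethylsilyloxy)-3-(3-methylbut-2-en-1-yl)phenyl]-2-(2,2-dimethylchroman-6-yl)ethan-1-one F3. Methylenation under the conditions of step 4 passes through the silylated Mannich base 3-(diisopropylamino)-1-[2,4-bis(tert-butyldimethylsilyloxy)-3-(3-methylbut-2-en-1-yl)phenyl]-2-(2,2-dimethylchroman-6-yl)propan-1-one F4 (not isolated) to the protected enone 1-[2,4-bis(tert-butyldimethylsilyloxy)-3-(3-methylbut-2-en-1-yl)phenyl]-2-(2,2-dimethylchroman-6-yl)prop-2-en-1-one F5, which cannot cyclise and can be purified and stored. Non-basic desilylation (Et3N·3HF, THF, 0 °C) releases 10 just before step 5.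

**Step 5** (the proposed new cyclization: low ee through uncatalysed tautomerisation of 11, or low rate). The fallback uses known chemistry, sets out from 10 and returns at 12. The ring is closed by the classical base-mediated oxa-Michael addition (Et3N, 10 mol%, CH2Cl2, rt) to racemic 7-hydroxy-3-(2,2-dimethylchroman-6-yl)-8-(3-methylbut-2-en-1-yl)chroman-4-one F6. This is resolved by preparative chiral supercritical-fluid chromatography on an amylose tris(3,5-dimethylphenylcarbamate) phase to give 12. The unwanted (3S)-7-hydroxy-3-(2,2-dimethylchroman-6-yl)-8-(3-methylbut-2-en-1-yl)chroman-4-one F7 is racemised back to F6 with Et3N and recycled.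

Further compounds
F1 | step 3 | 1-[2-hydroxy-4-(2-methylbut-3-yn-2-yloxy)phenyl]-2-(2,2-dimethylchroman-6-yl)ethan-1-one | C#CC(C)(C)Oc1ccc(C(=O)Cc2ccc3OC(C)(C)CCc3c2)c(O)c1
F2 | step 3 | 1-[2-hydroxy-4-(2-methylbut-3-en-2-yloxy)phenyl]-2-(2,2-dimethylchroman-6-yl)ethan-1-one | C=CC(C)(C)Oc1ccc(C(=O)Cc2ccc3OC(C)(C)CCc3c2)c(O)c1
F3 | step 4 | 1-[2,4-bis(tert-butyldimethylsilyloxy)-3-(3-methylbut-2-en-1-yl)phenyl]-2-(2,2-dimethylchroman-6-yl)ethan-1-one | CC(C)=CCc1c(O[Si](C)(C)C(C)(C)C)ccc(C(=O)Cc2ccc3OC(C)(C)CCc3c2)c1O[Si](C)(C)C(C)(C)C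
F4 | step 4 | 3-(diisopropylamino)-1-[2,4-bis(tert-butyldimethylsilyloxy)-3-(3-methylbut-2-en-1-yl)phenyl]-2-(2,2-dimethylchroman-6-yl)propan-1-one (racemic) | CC(C)=CCc1c(O[Si](C)(C)C(C)(C)C)ccc(C(=O)C(CN(C(C)C)C(C)C)c2ccc3OC(C)(C)CCc3c2)c1O[Si](C)(C)C(C)(C)C
F5 | step 4 | 1-[2,4-bis(tert-butyldimethylsilyloxy)-3-(3-methylbut-2-en-1-yl)phenyl]-2-(2,2-dimethylchroman-6-yl)prop-2-en-1-one | CC(C)=CCc1c(O[Si](C)(C)C(C)(C)C)ccc(C(=O)C(=C)c2ccc3OC(C)(C)CCc3c2)c1O[Si](C)(C)C(C)(C)C
F6 | step 5 | racemic 7-hydroxy-3-(2,2-dimethylchroman-6-yl)-8-(3-methylbut-2-en-1-yl)chroman-4-one | CC(C)=CCc1c(O)ccc2c1OCC(c1ccc3c(c1)CCC(C)(C)O3)C2=O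
F7 | step 5 | (3S)-7-hydroxy-3-(2,2-dimethylchroman-6-yl)-8-(3-methylbut-2-en-1-yl)chroman-4-one | CC(C)=CCc1c(O)ccc2c1OC[C@H](c1ccc3c(c1)CCC(C)(C)O3)C2=O
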